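The earlier runs and the new flask are simulated for substances that don't exist.

The reading falls at 2.0 min, and the meeting asked what stands in each flask at that moment.

| flask | substrate | partner | rival reagent | protic impurity | temperature | remark | time |
|---|---|---|---|---|---|---|---|
| north | 10 mM | 11 mM | 7 mM | 0.50 mM | 20 °C | run made earlier |  |
| south-west | 14 mM | 11 mM | 7 mM | 0.50 mM | 35 °C | run made earlier |  |
| south-east | 22 mM | 11 mM | 7 mM | 0.50 mM | 20 °C | run made earlier |  |
| west | 10 mM | 11 mM | 14 mM | 0.50 mM | 35 °C | run made earlier |  |
| winter | 10 mM (fed, over 1.5 min) | 11.0 mM | 7.00 mM | 0.500 mM |  | the addition at 15 °C, then warmed to 35 °C; the feed brings no volume worth counting | 2.0 min |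
| dusk | 10 mM | 11.0 mM | 7.00 mM (fed, over 1.5 min) | 0.500 mM | 35 °C | all else is in the flask from the start; the feed brings no volume worth counting | 2.0 min |
| summer | 10 mM | 11.0 mM | 7.00 mM (in portions, 3, over 1.5 min) | 0.500 mM | 35 °C | first portion at the start, last at 1.5 min | 2.0 min |
| midnight | 10 mM (fed, over 1.5 min) | 11.0 mM | 7.00 mM | 0.500 mM | 35 °C | all else is in the flask from the start; the feed brings no volume worth counting | 2.0 min |

1. the flask with the highest amount of target, in percent of the substrate charged ("all alike" if they lie within 1.5 percentage points) (winter / dusk / summer / midnight / all alike)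
2. final target, as a percentage of the substrate charged, in winter
3. final target, as a percentage of the substrate charged, in dusk
4. final target, as a percentage of the substrate charged, in summer
5. final target, as a percentage of the substrate charged, in midnight

north run (percent of the substrate charged)

| time / min | target / % |
|---|---|
| 0.333 | 12.7 |
| 0.833 | 24.8 |
| 1.33 | 31.0 |
| 2.00 | 38.2 |
| 3.00 | 42.8 |
| 4.00 | 42.6 |

south-west run (percent of the substrate charged)

| time / s | target / % |
|---|---|
| 10.0 | 16.1 |
| 20.0 | 19.7 |
| 30.0 | 20.4 |
| 50.0 | 16.3 |
| 80.0 | 15.2 |
| 90.0 | 15.1 |

south-east run (percent of the substrate charged)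

| time / min | target / % |
|---|---|
| 0.333 | 12.1 |
| 0.667 | 19.0 |
| 1.00 | 23.8 |
| 2.00 | 30.3 |
| 3.00 | 32.0 |

west run (percent of the substrate charged)

| time / s | target / % |
|---|---|
| 10.0 | 15.1 |
| 25.0 | 20.6 |
| 40.0 | 19.3 |
| 60.0 | 16.3 |
| 90.0 | 12.8 |

(standard deviation of a reading: 1 percentage point)

- the earlier runs were read with a standard deviation of 1 percentage point

The first speaker noted that target holds in north at 20 °C, 42.8 % at 3.00 min and 42.6 % at 4.00 min, but peaks and falls in west at 35 °C. She therefore proposed the fade rate, the fractional loss of target per minute spent warm after the peak, a first-order decay constant read from west between 25.0 s and 90.0 s: 0.439 min⁻¹.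

The second speaker objected that south-west, read from 30.0 s to 90.0 s, fades at 0.301 min⁻¹, so the number carries a spread. He also asked what a feed changes.

The third speaker said to follow one molecule of partner. It sits in each flask from the start, and at every moment it either couples with substrate or is lost. She therefore supposed that the fade is the loss of partner, that target follows the surviving partner, and that the clock counts warm minutes whatever is fed. The minutes record this as a supposition.

Extended to 2.0 min, west gives 10.3 % and south-west gives 13.0 %, and the meeting placed dusk, summer and midnight in that span. Winter is warm for 0.500 min, longer than the 25.0 s west took to peak. That puts winter near 19.9 %, about twice the west figure, and the meeting committed to winter first.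

The forecast also chose winter but stood higher than this reckoning, with winter 28 %, dusk 18.5 %, summer 17.5 % and midnight 15 %, noting that “Midnight exposes it to full rival”.

The flasks give winter 20.9 %, dusk 12.4 %, summer 12.4 % and midnight 11.0 %, so winter stands highest.

    substrate + partner ⇌ target (K = 44.0 M⁻¹, k = 2.50 M⁻¹ s⁻¹, Ea = 61.0 kJ mol⁻¹, ΔH = −81.0 kJ mol⁻¹)
    substrate + rival reagent → side product (k = 0.380 M⁻¹ s⁻¹, Ea = 51.0 kJ mol⁻¹)
    rival reagent + protic impurity → quenched reagent (k = 150 M⁻¹ s⁻¹, Ea = 51.0 kJ mol⁻¹)
    partner → decomposed reagent (k = 0.0100 s⁻¹, Ea = 90.0 kJ mol⁻¹)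
    (constants at 35 °C)

In midnight at 0.666 min, partner goes to decomposed reagent 1.1 times as fast as it couples with substrate (forward step alone). At 2.00 min that ratio is 0.53. Read as the third speaker's loss of partner, the fade rate over 2.0 min gives 41.6 % of the charge undecomposed, and midnight has 36.2 % of its partner undecomposed, free or bound in target. The neighbour of midnight charged with 44 mM of partner has 34.5 % undecomposed and 33.3 % target at 2.00 min.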